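(The data come from a simulation for substances that don't exist; the scatter is artificial.)

In a one-step world, G + D → E with equal charges, a flask is told by a count of turnovers: the run time divided by a turnover time, with the share reacted equal to the count over one plus the count. I want that count for four flasks.

| flask | G | D | temperature | remark | time |
|---|---|---|---|---|---|
| north-east | 0.14 M | 0.29 M | −10 °C | run made earlier |  |
| west | 0.58 M | 0.29 M | 23 °C | run made earlier |  |
| south-west | 0.29 M | 0.58 M | −10 °C | run made earlier |  |
| Sunday's | 0.29 M | 0.290 M |  | at −25 °C until 40 s, from then on at 35 °C | 2.0 min |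
| Wednesday's | 0.29 M | 0.290 M | −25 °C |  | 2.0 min |
| Monday's | 0.29 M | 0.290 M | 35 °C |  | 2.0 min |
| Thursday's | 0.29 M | 0.290 M | 5 °C |  | 2.0 min |

| run | time / s | E / % |
|---|---|---|
| north-east | 10.0 | 13.1 |
| north-east | 15.0 | 18.8 |
| north-east | 25.0 | 25.1 |
| north-east | 40.0 | 32.3 |
| west | 10.0 | 22.7 |
| south-west | 10.0 | 22.5 |
| south-west | 20.0 | 32.8 |
| south-west | 30.0 | 38.5 |
| south-west | 40.0 | 42.0 |

(scatter of a reading: 0.3 percentage points)

- percentages count the G that a species holds: one X counts as two
- candidate steps: E <-> J; 2 D -> Z; G + D -> E; 2 G -> X

* the best flask by amount of E, in percent of the G charged; "all alike" if 1.5 percentage points covers them all (Sunday's / Wednesday's / Monday's / Thursday's / all alike)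
* amount of E at the end, in percent of the G charged, Sunday's
* amount of E at the end, in percent of the G charged, Wednesday's
* amount of E at the end, in percent of the G charged, Monday's
* amount of E at the end, in percent of the G charged, Thursday's

From the first south-west reading, 22.5% after 10.0 s with cD at 0.58 M, I get 88.9 s as the turnover time, the time in which the starting rate at −10 °C would use up a charge with cG = cD = 0.290 M. The same world promises 59.3% in the south-west run at 40.0 s, but the reading is 42.0%, so the south-west run falls behind the one-step world.

Now the ladder. The west reading at 23 °C gives 44.1 s, shorter than the run of 2.0 min, so Monday's, hotter still, should be through its charge well before the end. At −10 °C the count is 1.35, and Thursday's lies between these rungs. For −25 °C I have no run, so I borrow the forecast's factor of 2.3, which gives 204 s, longer than the run. Wednesday's is therefore unfinished, with a one-step figure of 0.587 turnovers, or 37.0%, and I expect less E than that. Sunday's changes temperature at 40 s, before a single cold turnover, so its run is mostly hot.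

The forecast says Thursday's is best, with 40% for Sunday's, 30% for Wednesday's, 39% for Monday's and 40.5% for Thursday's; of the cold flask it writes “Wednesday's is unfinished at about 30%”.

The flasks give 33.0% for Sunday's, 21.4% for Wednesday's, 37.5% for Monday's and 29.1% for Thursday's, so Monday's is best.

    E ⇌ J (K = 0.830, k = 0.0140 s⁻¹, Ea = 77.0 kJ mol⁻¹, ΔH = −3.00 kJ mol⁻¹)
    2 D → Z (k = 0.0850 L mol⁻¹ s⁻¹, Ea = 44.0 kJ mol⁻¹)
    G + D → E (k = 0.220 L mol⁻¹ s⁻¹, Ea = 53.0 kJ mol⁻¹)
    2 G → X (k = 0.100 L mol⁻¹ s⁻¹, Ea = 40.0 kJ mol⁻¹)
    (constants at 5 °C)

In Sunday's at 2.00 min, the half-life of E by the forward turning into J alone is 1.9 s, short against the run of 2.0 min. There J stands at 24.1% beside E at 33.0%. Sunday's read at 30 s is still cold: its count, from my turnover time with the borrowed factor, is 0.147, which gives 12.8% in the one-step world. The computed reading is 9.17% of E, with 74.7% of G left.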